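Each closed vessel began with starting material and a small charge of protic impurity. On the list of suspects, two starting material give target, reversibly, and one starting material meets one protic impurity to give quenched substrate. The percentages count target by the starting material in it. So target plus starting material forms one pool, and the dimerisation leaves that pool unchanged.

| flask | starting material | protic impurity | temperature | remark | time |
|---|---|---|---|---|---|
| delta | 0.045 M | 0.0134 M | 18 °C | run made earlier |  |
| beta | 0.10 M | 0.0134 M | 34 °C | run made earlier |  |
| zeta | 0.067 M | 0.0067 M | 18 °C | run made earlier |  |
| cedar | 0.067 M | 0.0134 M | 10 °C |  | 80 min |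
| ash | 0.067 M | 0.0134 M | 25 °C |  | 80 min |
| elm | 0.067 M | 0.0134 M | 40 °C |  | 80 min |

| run | time / min | target / % | starting material / % |
|---|---|---|---|
| delta | 12.0 | 9.7 | 75.7 |
| delta | 25.0 | 13.8 | 63.4 |
| delta | 40.0 | 16.3 | 57.1 |
| delta | 50.0 | 19.6 | 52.5 |
| beta | 4.00 | 17.3 | 73.0 |
| beta | 8.00 | 25.5 | 62.3 |
| beta | 12.0 | 28.3 | 57.5 |
| beta | 15.0 | 31.0 | 55.3 |
| zeta | 12.0 | 14.1 | 78.3 |
| zeta | 25.0 | 23.1 | 68.2 |
| zeta | 40.0 | 29.5 | 60.1 |
| zeta | 50.0 | 32.3 | 56.9 |

(standard deviation of a reading: 0.5 percentage points)

- the flask that comes out highest in amount of target, in percent of the starting material charged, or "all alike" when all lie within 1.5 percentage points (cedar / ash / elm / all alike)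
- target at the end, in percent of the starting material charged, cedar
- target at the end, in percent of the starting material charged, ash
- target at the end, in percent of the starting material charged, elm

I set two amounts against each other: the charge of protic impurity and the charge of starting material. The three new flasks share one ratio of these, 20.0%. I called it the quench loss: the charge of protic impurity over the charge of starting material. It is the share of the charged starting material that the protic impurity, the limiting reagent of that step, can take. On the list the impurity has one path, so a slow quench delays this loss and does not change its size.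

The readings carried this. In the beta run the ratio was 13.4%, and the pool had lost 13.7% by 15.0 min. In the zeta run the ratio was 10.0%, and the pool had lost 10.8% by 50.0 min. In the delta run the ratio was 29.8%, and the loss was still climbing, at 27.9% by 50.0 min. So I expected a pool of 80.0% in each new flask once the quench had finished.

The forecast held that “the quench is fast and stoichiometric”, and it also took a pool of about 80%. It named ash highest, with 28% for cedar, 30.5% for ash and 22.5% for elm.

The flasks gave 28.8% in cedar, 31.9% in ash and 22.8% in elm, so ash came out highest, as forecast.

    2 starting material ⇌ target (K = 11.0 M⁻¹, k = 0.190 M⁻¹ min⁻¹, Ea = 49.0 kJ mol⁻¹, ΔH = −36.0 kJ mol⁻¹)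
    starting material + protic impurity → quenched substrate (k = 2.60 M⁻¹ min⁻¹, Ea = 49.0 kJ mol⁻¹)
    starting material → decomposition product (k = 5.80 × 10⁻⁵ min⁻¹, Ea = 96.0 kJ mol⁻¹)
    (constants at 25 °C)

In ash the quench loss of 20.0% stood as 20.0% of quenched substrate at 80.0 min. The half-life of the protic impurity by the quench in ash was 4.9 min at 4.45 min, much shorter than the 80 min of the run, and 0.039% of its charge remained at the end. Next I took the neighbour flask, like ash but with 0.27 M of starting material. Its quench loss came to 4.96%, lower than in ash, so I reckoned a pool of 95.0%. That flask ended with 4.96% of quenched substrate, 62.4% of target and 32.4% of starting material.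

The earlier runs and the new flask stem from a simulated flask with constants of no real substance, and the scatter is random.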